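## Structural features

The target consists of two fully substituted, phloroglucinol-type benzene rings joined by one methylene carbon that links C5 of ring A to C8 of ring B. Ring A carries the (R)-2-methylbutanoyl ketone on C1 between hydroxyls on C2 and C6, a methyl on C3 and a methoxy group on C4. Ring B is the benzene ring of a 5,7-dihydroxy-2,2,6-trimethylchroman-4-one. The only stereocentre is the carbon alpha to the ring A ketone; it has no stereogenic neighbour, is lost by enolisation, and so must be bought and kept away from strong base, hot acid and Lewis acids. Fragile elements are that centre, the oxidisable phenols, the diarylmethane (two electron-rich rings on one carbon can separate by retro-Michael or retro-Friedel–Crafts paths) and the pyranone, whose opening and reclosure would exchange O1 for O5. The real difficulty is regiochemical: C4a has two ortho oxygens (on C8a and on C5) and only one may become O1, and one of the three ring A oxygens must be methylated. The key step uses the fact that the oxygen on C8a lies between C8, which bears the bridge, and C4a, which bears hydrogen: a 1,1-dimethylpropargyl group on that oxygen can migrate only to C4a, and with O5 capped the ring can close only onto O1. One premise needs correcting: a single ketone can hydrogen-bond only one of the two ring A hydroxyls at a time, so the other is a free, fairly acidic phenol whose passivity must come from crowding and low nucleophilicity, not from chelation.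

## Logic of the disconnections

**23 to 22.** The two acetal O–CH2 bonds on O5 and O7 are cut. The caps are needed because O5 must carry no hydrogen during ring closure and both ring B oxygens must be inert to the etherification. Nothing is gained in skeleton; the gain is that the key step becomes regiochemically possible. The forward removal must not open the pyranone, cleave the diarylmethane or enolise the ketone, so it is set as dilute acid near room temperature, after everything else.

**22 to 21 to 19.** The C4 carbonyl is taken back to the C4 alcohol and then the C4–O bond is cut, leaving the C3=C4 alkene. The reason is that the ring-forming cascade delivers C4 at the alkene level. The forward hydration must place oxygen on C4 and not C3, and the oxidation must tolerate free phenols.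

**19 to 15 (key).** The C4a–C4 bond is cut; O1–C2 is kept on paper, although it is broken and re-formed in the event. Cutting here lets the ether tether decide which oxygen becomes O1. The pyran ring disappears and 15 is a diarylmethane carrying one ether. The forward step must be thermal and neutral, and C4a must be the only hydrogen-bearing ortho carbon.

**15 to 12 and 13.** The O1–C(Me)2 bond is cut. The skeleton and protecting groups of 15 are kept; what is changed is the control element. Because only one ring A hydroxyl is chelated, the etherification is run with enough base to deprotonate ring B as well, so that the most basic and least hindered phenoxide competes. Ring A is left unprotected on purpose: capping its hindered hydroxyls would need strong base on a ketone no longer masked as a vinylogous acid, and the free hydroxyls guard the stereocentre. This is still the weakest step of the route and has a fallback.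

**12 to 6 and 10.** The C8–CH2 bond is cut. An ortho-quinone methide from ring A and the phenol of ring B are the natural partners. Because 10 is symmetric, either ortho carbon gives the same product, and the electrophile has no free ring carbon of its own. The forward step must stop at mono-alkylation.

**6 to 5.** The C5–CH2 bond on ring A is cut (Mannich). C5 is the only unsubstituted carbon of 5, so there is no choice of site.

**5 to 4, then to 3 and 2, then to 1.** The O–CH3 bond on O4 and then the aryl–acyl bond are cut. The two free carbons of 3 are equivalent, so acylation has one outcome. The forward methylation must stay on the oxygen para to the ketone, and the acylation must not erode the configuration bought in 1.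

**10 to 8 to 7.** The aryl C–O bond para to the methyl group is cut (through a C–B bond), then the two acetal O–C bonds. 7 lacks the third oxygen, and a sterically governed C–H borylation puts it at the only unhindered position.

## Other disconnections considered

**Alternative 1:** Ring B is cut across C8–C8a and C4a–C5 into the bis-silyl dienol ether A1 and the bromodihydropyranone A2.
- Forward step: a Diels–Alder addition in which the unsubstituted diene terminus bonds to the oxygen-bearing carbon of A2 and the ketene acetal carbon bonds to the bromine-bearing carbon. Loss of HBr and of the methoxy and silyl groups would aromatise to A3. Hydrogenolysis of the benzyl ether would give the hydroxymethyl compound A4, which on heating would form a ring B quinone methide and alkylate 5 at its only free carbon to give 23.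
- In its favour: every substituent of ring B is placed by the two fragments, and O1 is fixed because the pyranone oxygen already sits on C8a. A3 has free phenols, so no acid is used after the chromanone exists, and no phenol has to be etherified selectively. On these two points it is better than the chosen plan.
- Against it here: A2 is a vinylogous ester and a weak dienophile, the diene is tetrasubstituted and hydrolytically sensitive, and its methyl-bearing terminus must bond to a carbon that becomes fully substituted. Each fragment needs several steps, so the count would not fall below the chosen plan (estimated two or three steps more).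
- Comparison: on structure both fix O1 by construction. On mechanism the chosen cascade is unimolecular and better precedented for aryl ethers than this cycloaddition is for so hindered a pair. On step economy the chosen plan is shorter; on end-game protecting-group economy the alternative is better.

**Alternative 2:** The pyranone is cut at C8a–O1, C4a–C4 and O1–C2, giving the ortho-silylaryl triflate A5 and 3-methylbut-2-enoic acid A6.
- Forward step: fluoride would unmask the strained triple bond between C4a and C8a. The carboxylate oxygen would add at C8a (meta to the C5 oxygen), the aryl anion at C4a would take the acyl group, and the phenoxide would close onto the enone to give A7. Acetal removal would give A8, which would be joined at C8, its only free carbon, to the quinone methide from 6.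
- In its favour: the chromanone arrives at the right oxidation level in one step, so no hydration and oxidation are needed. A5 should be reachable from 10 in three routine steps, and because 10 is symmetric the question of which ortho carbon is silylated does not arise. No phenol needs selective etherification, and the acid deprotection happens before the bridge exists. On chemoselectivity it is better than the chosen plan, and on step count it is its equal (about twelve steps).
- Against it here: acyl transfer competes with simple O-arylation and with protonation of the aryl anion, and the precedent is for far less substituted arynes. The final union must be made on an unprotected, acyl-deactivated chromanone.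
- Comparison: the chosen plan is better in the reliability of the ring-forming event itself (neutral, thermal, no external partner) and in making the bridge while ring B is still a strongly nucleophilic phenol.

**Alternative 3:** Ring A is cut across C3–C4, C1–C2 and C4–C5 (ring A numbering) into the cyclobutenone A9 and the siloxyalkyne A10.
- Forward step: heating would open A9 to a vinylketene, (2+2) addition of A10 would give a new cyclobutenone, and a second four-electron opening followed by six-electron closure and enolisation would give the phenol A11.
- In its favour: the three ring A oxygens emerge differentiated (free hydroxyl on C4 for methylation, silyl ether on C2, ethyl ether on C6). That removes the selective methylation of the chosen plan, and on this point it is better. The cascade is also neutral and thermal.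
- Against it here: it does not address O1 at all, since the ring B chromanone must be made first by another method. A9 requires alkylation of a cyclobutenone enolate with a labile, electron-rich benzylic halide. After A11 there would be at least five steps (methylation, desilylation, introduction of the (R)-acyl group on C1, de-ethylation, debenzylation) against three in the chosen plan. The acylation would bring the stereocentre in late under Lewis acid, and the ethyl ether would need BCl3 next to the pyranone.
- Comparison: on step economy and on safety of the stereocentre the chosen plan is clearly ahead; on ring A oxygen differentiation the alternative is better.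

Key step: step 9

Remark on the chemistry: the structures of 15 and 19 are consistent as drawn; the correction concerns only the chelation premise. 20 and 21 are carried as mixtures of C4 epimers, which converge in step 11. 1, 3, 7 and 13 are bought.

## Route

Step 1
Reactants: 1 (R)-2-methylbutanoic acid
Product: 2 (R)-2-methylbutanoyl chloride
Conditions: (COCl)2 (1.2 equiv), DMF (cat.), CH2Cl2, 0 °C → rt
Reagents that add atoms: oxalyl chloride, ClC(=O)C(=O)Cl
Why: Acid chloride formation through the Vilsmeier-type chloroiminium from DMF; no base is present and the temperature is low, so ketene formation and loss of the (R) configuration should be avoided.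

Step 2
Reactants: 3 2-methylphloroglucinol (2-methylbenzene-1,3,5-triol); 2 (R)-2-methylbutanoyl chloride
Product: 4 (R)-1-(2,4,6-trihydroxy-3-methylphenyl)-2-methylbutan-1-one
Conditions: AlCl3 (3 equiv), PhNO2/CH2Cl2, 0 °C → rt; cold aq HCl
Reagents that add atoms: none
Why: Friedel–Crafts C-acylation; the two unsubstituted carbons of 3 are equivalent, so one regioisomer should form, and the chelated product is deactivated towards a second acylation. The reaction is held at or below room temperature because enolisation of the acylium ion or of the complexed ketone is the only way the stereocentre could erode.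

Step 3
Reactants: 4 (R)-1-(2,4,6-trihydroxy-3-methylphenyl)-2-methylbutan-1-one
Product: 5 (R)-1-(2,6-dihydroxy-4-methoxy-3-methylphenyl)-2-methylbutan-1-one
Conditions: Me2SO4 (1.0 equiv), K2CO3 (1.0 equiv), acetone, rt
Reagents that add atoms: dimethyl sulfate, COS(=O)(=O)OC
Why: Williamson O-methylation under stoichiometric control: the hydroxyl para to the ketone is the most acidic and is not hydrogen-bonded, so one equivalent of base should place the anion, and the methyl group, there. As a phenoxide the aryl ketone is a vinylogous carboxylate and should not enolise.

Step 4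
Reactants: 5 (R)-1-(2,6-dihydroxy-4-methoxy-3-methylphenyl)-2-methylbutan-1-one
Product: 6 (R)-1-[3-[(dimethylamino)methyl]-2,6-dihydroxy-4-methoxy-5-methylphenyl]-2-methylbutan-1-one
Conditions: Me2N=CH2+ I− (1.1 equiv), CH2Cl2, rt; aq NaHCO3
Reagents that add atoms: N,N-dimethylmethyleneiminium iodide (Eschenmoser's salt), C[N+](C)=C.[I-]
Why: Mannich aminomethylation of a phenol at the only unsubstituted ring carbon, which is ortho to a hydroxyl; the mild, base-free conditions leave the stereocentre alone and do not yet release the quinone methide.

Step 5
Reactants: 7 2-methylresorcinol (2-methylbenzene-1,3-diol)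
Product: 8 1,3-bis(methoxymethoxy)-2-methylbenzene
Conditions: MOMCl (2.5 equiv), iPr2NEt (3 equiv), CH2Cl2, 0 °C → rt
Reagents that add atoms: chloromethyl methyl ether, COCCl
Why: Williamson-type acetal formation on both phenols; the methoxymethyl group is small, has no O–H for the later hydrogen shift, and survives base, heat and radical conditions.

Step 6
Reactants: 8 1,3-bis(methoxymethoxy)-2-methylbenzene
Product: 10 3,5-bis(methoxymethoxy)-4-methylphenol, via aryl pinacol boronate 9 (not isolated)
Conditions: B2pin2 (0.6 equiv), [Ir(OMe)(cod)]2 (1.5 mol%), 4,4'-di-tert-butyl-2,2'-bipyridine (3 mol%), THF, 80 °C; then 30% H2O2, aq NaOH, 0 °C → rt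
Reagents that add atoms: hydrogen peroxide, OO; bis(pinacolato)diboron, CC1(C)OB(OC1(C)C)B1OC(C)(C)C(C)(C)O1 (its boron is carried only in 9)
Why: Iridium-catalysed aromatic C–H borylation is governed by sterics and should take the only C–H without an ortho neighbour, the one para to the methyl group. Alkaline peroxide then oxidises the carbon–boron bond to the phenol at the same position, and the acetals are stable to both stages.

Step 7
Reactants: 6 (R)-1-[3-[(dimethylamino)methyl]-2,6-dihydroxy-4-methoxy-5-methylphenyl]-2-methylbutan-1-one; 10 3,5-bis(methoxymethoxy)-4-methylphenol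
Product: 12 (R)-1-[2,6-dihydroxy-5-[[6-hydroxy-2,4-bis(methoxymethoxy)-3-methylphenyl]methyl]-4-methoxy-3-methylphenyl]-2-methylbutan-1-one, via ring A ortho-quinone methide 11 (not isolated)
Conditions: 10 (2.5 equiv), toluene, 105 °C, Ar
Reagents that add atoms: none
Why: Thermal loss of dimethylamine from the ortho-hydroxybenzylamine gives quinone methide 11, and phenol 10 adds through its ortho carbon in a Michael-type C-alkylation followed by re-aromatisation. The two ortho carbons of 10 are equivalent and the para carbon is blocked, 11 has no free ring carbon with which to attack itself, and the recoverable excess of 10 should hold back a second alkylation.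

Step 8
Reactants: 12 (R)-1-[2,6-dihydroxy-5-[[6-hydroxy-2,4-bis(methoxymethoxy)-3-methylphenyl]methyl]-4-methoxy-3-methylphenyl]-2-methylbutan-1-one; 13 2-methylbut-3-yn-2-ol
Product: 15 (R)-1-[2,6-dihydroxy-4-methoxy-3-methyl-5-[[2,4-bis(methoxymethoxy)-3-methyl-6-(2-methylbut-3-yn-2-yloxy)phenyl]methyl]phenyl]-2-methylbutan-1-one, via 2-methylbut-3-yn-2-yl trifluoroacetate 14 (not isolated)
Conditions: 13 (1.3 equiv), (CF3CO)2O (1.3 equiv), DBU (1.6 equiv), MeCN, −5 °C; then 12, CuCl2·2H2O (1 mol%), DBU (2.5 equiv), MeCN, −5 → 0 °C
Reagents that add atoms: trifluoroacetic anhydride, O=C(OC(=O)C(F)(F)F)C(F)(F)F (its acyl group is carried only in 14)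
Why: Copper-catalysed propargylic etherification: the alkyne of 14 forms a copper acetylide that loses trifluoroacetate to a copper allenylidene, and a phenoxide adds at the tertiary carbon. With enough amidine to deprotonate ring B as well as the acidic ring A site, the ring B phenoxide is the most basic oxygen and has one open ortho side, whereas the ring A oxygens are either chelated or part of a vinylogous carboxylate flanked on both sides, so the tertiary electrophile should go to ring B. The base meets the ketone as its phenoxide, which protects the stereocentre.

Step 9
Reactants: 15 (R)-1-[2,6-dihydroxy-4-methoxy-3-methyl-5-[[2,4-bis(methoxymethoxy)-3-methyl-6-(2-methylbut-3-yn-2-yloxy)phenyl]methyl]phenyl]-2-methylbutan-1-one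
Product: 19 (R)-1-[5-[[5,7-bis(methoxymethoxy)-2,2,6-trimethyl-2H-chromen-8-yl]methyl]-2,6-dihydroxy-4-methoxy-3-methylphenyl]-2-methylbutan-1-one, via allenyl cyclohexadienone 16 (not isolated), via ortho-allenylphenol 17 (not isolated), via ring B ortho-quinone methide 18 (not isolated)
Conditions: o-xylene (degassed, 0.02 M), 130 °C, Ar
Reagents that add atoms: none
Why: This is the aromatic propargyl Claisen cascade, the standard thermal conversion of aryl 1,1-dimethylpropargyl ethers into 2,2-dimethyl-2H-chromenes. A concerted (3,3) sigmatropic shift cleaves O1–C2 and bonds the alkyne terminus to C4a, the only hydrogen-bearing ortho carbon, giving allenyl dienone 16, which enolises to ortho-allenylphenol 17. A 1,5-hydrogen shift from the new O1–H to the central allene carbon gives the (Z)-dienone 18, an ortho-quinone methide. The ring closes by a thermally allowed, disrotatory six-electron oxa-electrocyclisation of 18, in which O1 bonds to the dimethyl-bearing carbon and the pyran ring forms. No stereocentre is created: C2 carries two methyl groups and the sp3 ring carbon of 16 is lost on enolisation. Regioselectivity needs the shift to end at C4a and the closure to use O1; the bridge on C8 secures the first (a shift there gives a dienone that cannot enolise and is expected to revert), and the methoxymethyl cap on O5, which has no hydrogen to start a competing 1,5-shift, secures the second. Chemoselectivity needs the ring A hydroxyls, the acetals and the diarylmethane to stay passive, which the absence of acid, base and metal should ensure. The same neutrality and the chelated ketone should keep the (R) centre intact.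

Step 10
Reactants: 19 (R)-1-[5-[[5,7-bis(methoxymethoxy)-2,2,6-trimethyl-2H-chromen-8-yl]methyl]-2,6-dihydroxy-4-methoxy-3-methylphenyl]-2-methylbutan-1-one
Product: 21 (2R)-1-[2,6-dihydroxy-5-[[4-hydroxy-5,7-bis(methoxymethoxy)-2,2,6-trimethyl-3,4-dihydro-2H-chromen-8-yl]methyl]-4-methoxy-3-methylphenyl]-2-methylbutan-1-one (both C4 epimers), via benzylic hydroperoxide 20 (not isolated)
Conditions: Co(acac)2 (20 mol%), PhSiH3 (3 equiv), O2 (1 atm), THF, 0 °C → rt; then PPh3
Reagents that add atoms: dioxygen, O=O
Why: Mukaiyama hydration: the cobalt hydride formed from Co(acac)2 and the silane transfers a hydrogen atom to C3, so the radical sits at benzylic C4 and is trapped there by O2; silane and then PPh3 reduce the peroxide to the alcohol. The new C4 centre forms without control and is erased in step 11; arenes, acetals and the ketone are not substrates for hydrogen atom transfer.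

Step 11
Reactants: 21 (2R)-1-[2,6-dihydroxy-5-[[4-hydroxy-5,7-bis(methoxymethoxy)-2,2,6-trimethyl-3,4-dihydro-2H-chromen-8-yl]methyl]-4-methoxy-3-methylphenyl]-2-methylbutan-1-one
Product: 22 (R)-1-[5-[[5,7-bis(methoxymethoxy)-2,2,6-trimethyl-4-oxo-3,4-dihydro-2H-chromen-8-yl]methyl]-2,6-dihydroxy-4-methoxy-3-methylphenyl]-2-methylbutan-1-one
Conditions: MnO2 (activated, 15 equiv), CH2Cl2, rt
Reagents that add atoms: none
Why: Heterogeneous MnO2 oxidises benzylic alcohols selectively and converges both C4 epimers on one ketone. It is preferred to hypervalent iodine reagents, which can dearomatise fully substituted phenols such as those of ring A.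

Step 12
Reactants: 22 (R)-1-[5-[[5,7-bis(methoxymethoxy)-2,2,6-trimethyl-4-oxo-3,4-dihydro-2H-chromen-8-yl]methyl]-2,6-dihydroxy-4-methoxy-3-methylphenyl]-2-methylbutan-1-one
Product: 23 (R)-1-[5-[(5,7-dihydroxy-2,2,6-trimethyl-4-oxo-3,4-dihydro-2H-chromen-8-yl)methyl]-2,6-dihydroxy-4-methoxy-3-methylphenyl]-2-methylbutan-1-one (CNP0303209.1)
Conditions: 2 M aq HCl, MeOH/THF, rt → 35 °C
Reagents that add atoms: none
Why: Acid-catalysed methanolysis of the two aryl methoxymethyl acetals; the one on O5 is peri to the new carbonyl and should leave first. Dilute acid near room temperature is far below what retro-oxa-Michael opening of the pyranone, cleavage of the diarylmethane or enolisation of the chelated ketone would need, so O1, the bridge and the (R) centre should be kept.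

## Compound list

1 | (R)-2-methylbutanoic acid | CC[C@@H](C)C(=O)O | starting material
2 | (R)-2-methylbutanoyl chloride | CC[C@@H](C)C(Cl)=O | intermediate
3 | 2-methylphloroglucinol (2-methylbenzene-1,3,5-triol) | Cc1c(O)cc(O)cc1O | starting material
4 | (R)-1-(2,4,6-trihydroxy-3-methylphenyl)-2-methylbutan-1-one | CC[C@@H](C)C(=O)c1c(O)c(C)c(O)cc1O | intermediate
5 | (R)-1-(2,6-dihydroxy-4-methoxy-3-methylphenyl)-2-methylbutan-1-one | CC[C@@H](C)C(=O)c1c(O)c(C)c(OC)cc1O | intermediate
6 | (R)-1-[3-[(dimethylamino)methyl]-2,6-dihydroxy-4-methoxy-5-methylphenyl]-2-methylbutan-1-one | CC[C@@H](C)C(=O)c1c(O)c(C)c(OC)c(CN(C)C)c1O | intermediate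
7 | 2-methylresorcinol (2-methylbenzene-1,3-diol) | Cc1c(O)cccc1O | starting material
8 | 1,3-bis(methoxymethoxy)-2-methylbenzene | COCOc1cccc(OCOC)c1C | intermediate
9 | 2-[3,5-bis(methoxymethoxy)-4-methylphenyl]-4,4,5,5-tetramethyl-1,3,2-dioxaborolane | COCOc1cc(B2OC(C)(C)C(C)(C)O2)cc(OCOC)c1C | intermediate (not isolated)
10 | 3,5-bis(methoxymethoxy)-4-methylphenol | COCOc1cc(O)cc(OCOC)c1C | intermediate
11 | (R)-3-hydroxy-5-methoxy-4-methyl-2-(2-methylbutanoyl)-6-methylidenecyclohexa-2,4-dien-1-one | CC[C@@H](C)C(=O)C1=C(O)C(C)=C(OC)C(=C)C1=O | intermediate (not isolated)
12 | (R)-1-[2,6-dihydroxy-5-[[6-hydroxy-2,4-bis(methoxymethoxy)-3-methylphenyl]methyl]-4-methoxy-3-methylphenyl]-2-methylbutan-1-one | CC[C@@H](C)C(=O)c1c(O)c(C)c(OC)c(Cc2c(OCOC)c(C)c(OCOC)cc2O)c1O | intermediate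
13 | 2-methylbut-3-yn-2-ol | CC(C)(O)C#C | starting material
14 | 2-methylbut-3-yn-2-yl 2,2,2-trifluoroacetate | CC(C)(C#C)OC(=O)C(F)(F)F | intermediate (not isolated)
15 | (R)-1-[2,6-dihydroxy-4-methoxy-3-methyl-5-[[2,4-bis(methoxymethoxy)-3-methyl-6-(2-methylbut-3-yn-2-yloxy)phenyl]methyl]phenyl]-2-methylbutan-1-one | CC[C@@H](C)C(=O)c1c(O)c(C)c(OC)c(Cc2c(OCOC)c(C)c(OCOC)cc2OC(C)(C)C#C)c1O | intermediate
16 | (R)-1-[2,6-dihydroxy-4-methoxy-3-methyl-5-[[2,4-bis(methoxymethoxy)-3-methyl-5-(3-methylbuta-1,2-dienyl)-6-oxocyclohexa-1,3-dienyl]methyl]phenyl]-2-methylbutan-1-one (ring sp3 carbon unspecified) | CC[C@@H](C)C(=O)c1c(O)c(C)c(OC)c(CC2=C(OCOC)C(C)=C(OCOC)C(C=C=C(C)C)C2=O)c1O | intermediate (not isolated)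
17 | (R)-1-[2,6-dihydroxy-5-[[2-hydroxy-4,6-bis(methoxymethoxy)-5-methyl-3-(3-methylbuta-1,2-dienyl)phenyl]methyl]-4-methoxy-3-methylphenyl]-2-methylbutan-1-one | CC[C@@H](C)C(=O)c1c(O)c(C)c(OC)c(Cc2c(OCOC)c(C)c(OCOC)c(C=C=C(C)C)c2O)c1O | intermediate (not isolated)
18 | (R)-1-[2,6-dihydroxy-4-methoxy-3-methyl-5-[[(5Z)-2,4-bis(methoxymethoxy)-3-methyl-5-(3-methylbut-2-enylidene)-6-oxocyclohexa-1,3-dienyl]methyl]phenyl]-2-methylbutan-1-one | CC[C@@H](C)C(=O)c1c(O)c(C)c(OC)c(CC2=C(OCOC)C(C)=C(OCOC)/C(=C/C=C(C)C)C2=O)c1O | intermediate (not isolated)
19 | (R)-1-[5-[[5,7-bis(methoxymethoxy)-2,2,6-trimethyl-2H-chromen-8-yl]methyl]-2,6-dihydroxy-4-methoxy-3-methylphenyl]-2-methylbutan-1-one | CC[C@@H](C)C(=O)c1c(O)c(C)c(OC)c(Cc2c(OCOC)c(C)c(OCOC)c3C=CC(C)(C)Oc23)c1O | intermediate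
20 | (2R)-1-[5-[[4-hydroperoxy-5,7-bis(methoxymethoxy)-2,2,6-trimethyl-3,4-dihydro-2H-chromen-8-yl]methyl]-2,6-dihydroxy-4-methoxy-3-methylphenyl]-2-methylbutan-1-one (both C4 epimers) | CC[C@@H](C)C(=O)c1c(O)c(C)c(OC)c(Cc2c(OCOC)c(C)c(OCOC)c3C(OO)CC(C)(C)Oc23)c1O | intermediate (not isolated)
21 | (2R)-1-[2,6-dihydroxy-5-[[4-hydroxy-5,7-bis(methoxymethoxy)-2,2,6-trimethyl-3,4-dihydro-2H-chromen-8-yl]methyl]-4-methoxy-3-methylphenyl]-2-methylbutan-1-one (both C4 epimers) | CC[C@@H](C)C(=O)c1c(O)c(C)c(OC)c(Cc2c(OCOC)c(C)c(OCOC)c3C(O)CC(C)(C)Oc23)c1O | intermediate
22 | (R)-1-[5-[[5,7-bis(methoxymethoxy)-2,2,6-trimethyl-4-oxo-3,4-dihydro-2H-chromen-8-yl]methyl]-2,6-dihydroxy-4-methoxy-3-methylphenyl]-2-methylbutan-1-one | CC[C@@H](C)C(=O)c1c(O)c(C)c(OC)c(Cc2c(OCOC)c(C)c(OCOC)c3c2OC(C)(C)CC3=O)c1O | intermediate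
23 | (R)-1-[5-[(5,7-dihydroxy-2,2,6-trimethyl-4-oxo-3,4-dihydro-2H-chromen-8-yl)methyl]-2,6-dihydroxy-4-methoxy-3-methylphenyl]-2-methylbutan-1-one | CC[C@@H](C)C(=O)c1c(O)c(C)c(OC)c(Cc2c(O)c(C)c(O)c3c2OC(C)(C)CC3=O)c1O | target

## Step count and least certain steps

Total: 12 steps. Longest linear sequence: 10 steps (1, 2, 3, 4, 7, 8, 9, 10, 11, 12); the ring B branch (5, 6) joins at step 7.

**Step 9 (key step).** The likeliest failure is migration of the propargyl group to the substituted ortho carbon C8, followed by intramolecular cycloaddition of the allene onto the dienone instead of reversion. A second risk is slow conversion that forces temperatures at which the acetals or the diarylmethane start to fragment. The fallback sets out from 15 and comes back at 19. It replaces the sigmatropic path by cationic gold catalysis, (Ph3P)AuNTf2 (monovalent gold) in CH2Cl2 at room temperature: the alkyne is activated as a π-complex, C4a attacks in a 6-endo Friedel–Crafts-type hydroarylation, and protodeauration gives the chromene. O1–C2 is never broken, so O1 stays fixed by the ether, and no new compound is involved.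

**Step 8.** The likeliest failure is loss of chemoselectivity: etherification at a ring A oxygen (its acidic hydroxyl is deprotonated first) or at two oxygens. The fallback sets out from 10 and 14 and comes back at 23, using 6; it gives up the bridged precursor and runs the same rearrangement on the symmetric ether, where there is only one phenol and the two ortho carbons are equivalent.
- 10 would be etherified with 14 under the conditions of step 8 to give 1,3-bis(methoxymethoxy)-2-methyl-5-(2-methylbut-3-yn-2-yloxy)benzene F1.
- Heating in o-xylene would give 5,7-bis(methoxymethoxy)-2,2,6-trimethyl-2H-chromene F2.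
- Hydration as in step 10 would pass through 4-hydroperoxy-5,7-bis(methoxymethoxy)-2,2,6-trimethylchromane F3 to 5,7-bis(methoxymethoxy)-2,2,6-trimethylchroman-4-ol F4.
- MnO2 would give 5,7-bis(methoxymethoxy)-2,2,6-trimethylchroman-4-one F5, and dilute methanolic HCl would give 5,7-dihydroxy-2,2,6-trimethylchroman-4-one F6.
- F6 has one free aromatic carbon, C8, ortho to the C7 hydroxyl. Heating it with 6 in toluene would generate 11 and alkylate C8 to give 23.
- The price is a final union on an unprotected, acyl-deactivated ring.

**Step 7.** The likeliest failure is over-alkylation: 12 still has an activated ortho C–H (C4a) and can take a second quinone methide, while reversible O-alkylation can drain 11 into oligomers. The fallback sets out from 10 and 5 and comes back at 12, reversing the roles of the partners. 10 would be aminomethylated with Eschenmoser's salt to 2-[(dimethylamino)methyl]-3,5-bis(methoxymethoxy)-4-methylphenol F7. Heating F7 with 5 would release 3,5-bis(methoxymethoxy)-4-methyl-6-methylidenecyclohexa-2,4-dien-1-one F8, which 5 would capture at its single free carbon, so the nucleophile can be alkylated only once.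

**Step 3.** The likeliest failure is leakage of methylation to an ortho oxygen and double methylation, because the non-chelated ortho hydroxyl is only a little less acidic than the para one. The fallback sets out from 2 and comes back at 5, replacing selective methylation by selective demethylation and bypassing step 2. Commercial 1,3,5-trimethoxy-2-methylbenzene F9 would be acylated with 2 (SnCl4, CH2Cl2, −20 °C; its two free carbons are equivalent) to (R)-1-(2,4,6-trimethoxy-3-methylphenyl)-2-methylbutan-1-one F10. Excess BCl3 (CH2Cl2, −78 → 0 °C) would then cleave only the two methoxy groups that can chelate boron with the ketone, leaving the para one. The configurational purity would have to be checked after the Lewis acid stage.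

## Further compounds

F0 | step 9 | none | none
F1 | step 8 | 1,3-bis(methoxymethoxy)-2-methyl-5-(2-methylbut-3-yn-2-yloxy)benzene | COCOc1cc(OC(C)(C)C#C)cc(OCOC)c1C
F2 | step 8 | 5,7-bis(methoxymethoxy)-2,2,6-trimethyl-2H-chromene | COCOc1cc2OC(C)(C)C=Cc2c(OCOC)c1C
F3 | step 8 | 4-hydroperoxy-5,7-bis(methoxymethoxy)-2,2,6-trimethylchromane (racemic) | COCOc1cc2OC(C)(C)CC(OO)c2c(OCOC)c1C
F4 | step 8 | 5,7-bis(methoxymethoxy)-2,2,6-trimethylchroman-4-ol (racemic) | COCOc1cc2OC(C)(C)CC(O)c2c(OCOC)c1C
F5 | step 8 | 5,7-bis(methoxymethoxy)-2,2,6-trimethylchroman-4-one | COCOc1cc2OC(C)(C)CC(=O)c2c(OCOC)c1C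
F6 | step 8 | 5,7-dihydroxy-2,2,6-trimethylchroman-4-one | Cc1c(O)cc2OC(C)(C)CC(=O)c2c1O
F7 | step 7 | 2-[(dimethylamino)methyl]-3,5-bis(methoxymethoxy)-4-methylphenol | CN(C)Cc1c(O)cc(OCOC)c(C)c1OCOC
F8 | step 7 | 3,5-bis(methoxymethoxy)-4-methyl-6-methylidenecyclohexa-2,4-dien-1-one | C=C1C(=O)C=C(OCOC)C(C)=C1OCOC
F9 | step 3 | 1,3,5-trimethoxy-2-methylbenzene | COc1cc(OC)c(C)c(OC)c1
F10 | step 3 | (R)-1-(2,4,6-trimethoxy-3-methylphenyl)-2-methylbutan-1-one | CC[C@@H](C)C(=O)c1c(OC)cc(OC)c(C)c1OC
A1 | alternative 1 | 5-(benzyloxy)-1-methoxy-2-methyl-1,3-bis(trimethylsilyloxy)penta-1,3-diene | COC(O[Si](C)(C)C)=C(C)C(O[Si](C)(C)C)=CCOCc1ccccc1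
A2 | alternative 1 | 5-bromo-2,2-dimethyl-2,3-dihydro-4H-pyran-4-one | CC1(C)CC(=O)C(Br)=CO1
A3 | alternative 1 | 8-(benzyloxymethyl)-5,7-dihydroxy-2,2,6-trimethylchroman-4-one | Cc1c(O)c(COCc2ccccc2)c2OC(C)(C)CC(=O)c2c1O
A4 | alternative 1 | 5,7-dihydroxy-8-(hydroxymethyl)-2,2,6-trimethylchroman-4-one | Cc1c(O)c(CO)c2OC(C)(C)CC(=O)c2c1O
A5 | alternative 2 | 3,5-bis(methoxymethoxy)-4-methyl-2-(trimethylsilyl)phenyl trifluoromethanesulfonate | COCOc1cc(OS(=O)(=O)C(F)(F)F)c([Si](C)(C)C)c(OCOC)c1C
A6 | alternative 2 | 3-methylbut-2-enoic acid | CC(C)=CC(=O)O
A7 | alternative 2 | 5,7-bis(methoxymethoxy)-2,2,6-trimethylchroman-4-one | COCOc1cc2OC(C)(C)CC(=O)c2c(OCOC)c1C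
A8 | alternative 2 | 5,7-dihydroxy-2,2,6-trimethylchroman-4-one | Cc1c(O)cc2OC(C)(C)CC(=O)c2c1O
A9 | alternative 3 | 4-[[5,7-bis(benzyloxy)-2,2,6-trimethyl-4-oxochroman-8-yl]methyl]-3-ethoxycyclobut-2-en-1-one (racemic) | CCOC1=CC(=O)C1Cc1c(OCc2ccccc2)c(C)c(OCc2ccccc2)c2c1OC(C)(C)CC2=O
A10 | alternative 3 | triisopropyl(prop-1-yn-1-yloxy)silane | CC#CO[Si](C(C)C)(C(C)C)C(C)C
A11 | alternative 3 | 5,7-bis(benzyloxy)-8-[[6-ethoxy-2-hydroxy-3-methyl-4-(triisopropylsilyloxy)phenyl]methyl]-2,2,6-trimethylchroman-4-one | Cc1c(O)c(Cc2c(OCc3ccccc3)c(C)c(OCc3ccccc3)c3c2OC(C)(C)CC3=O)c(OCC)cc1O[Si](C(C)C)(C(C)C)C(C)C
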